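A direct plan would build each flavonoid half through a chalcone. A protected 4'-fluoroflavone A1 would be joined to 4-(benzyloxy)-3-hydroxybenzaldehyde A2 by SNAr to give the diaryl ether aldehyde A3. Aldol condensation of A3 with 2',6'-dihydroxy-4'-methoxyacetophenone A4 would give chalcone A5, an enantioselective oxa-Michael closure would set C2, and hydrogenolysis would finish.
Its weakest steps would be:
- The SNAr ether formation: the fluoride is activated only by a para chromonyl group, so carbonate in DMSO above 100 °C would be needed on a base-labile γ-pyrone next to an aldehyde.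
- The late aldol condensation of unprotected A4 as its trianion with the most advanced intermediate: the enolate is a poor nucleophile, and the 2',6'-dihydroxychalcone tends to close racemically on work-up.
- The asymmetric oxa-Michael closure of A5: the enone has no activating group, uncatalysed closure competes and the flavanone can reopen, so the only stereocentre would rest on an untested last C–O bond formation.

**Retrosynthetic overview**
Both halves are cut at the bond between C2 of ring C and ring B, not inside the pyranone ring. The two ring A/ring C bicycles are closed first as C2-unsubstituted chromones, and a small diaryl ether holding both B rings is made in one step from simple arenes.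
The flavone C2–aryl bond comes from C2 zincation of one chromone and Negishi coupling. The flavanone C2–C1' bond is formed last, by rhodium-catalysed asymmetric 1,4-addition of the complete flavone-bearing arylboronic acid to the second chromone.
This one step joins the two halves and sets the only stereocentre, C2 of the flavanone ring C, under catalyst control. There is no chalcone, no SNAr on a flavone and no late aldol, and after C2 is set only a neutral hydrogenolysis follows.

Key step: step 7

Assumption: the (S)-configured biaryl bisphosphine is taken to deliver the aryl group to the Re face of C2 of the chromone (giving 2S), by analogy with the (S)-BINAP/2-cyclohexenone model of the Hayashi–Miyaura reaction. If a model addition showed the opposite sense, the (R)-ligand would be used with no other change.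

**Step 1**
Reactants: 1 4-bromophenol; 2 [2-(benzyloxy)-5-chlorophenyl]boronic acid
Product: 3 1-(benzyloxy)-2-(4-bromophenoxy)-4-chlorobenzene
Conditions: 2 (2.0 equiv), Cu(OAc)2 (1.0 equiv), pyridine (5 equiv), 4 Å molecular sieves, CH2Cl2, dry air, rt, 48 h
Reagents that add atoms: none
Why: Chan–Lam oxidative C–O coupling, in which the arylboronic acid transmetalates to the copper phenoxide and reductive elimination from trivalent copper gives the diaryl ether at room temperature (air reoxidises the copper), while the aryl bromide and aryl chloride stay untouched and serve as two handles of different reactivity.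

**Step 2**
Reactants: 4 1-[2,4-bis(benzyloxy)-6-hydroxyphenyl]ethan-1-one
Product: 6 5,7-bis(benzyloxy)-4H-chromen-4-one, via (E)-1-[2,4-bis(benzyloxy)-6-hydroxyphenyl]-3-(dimethylamino)prop-2-en-1-one 5 (not isolated)
Conditions: Me2NCH(OMe)2 (3 equiv), toluene, 100 °C, 3 h; evaporate; conc. HCl (2 equiv), CH2Cl2, rt, 2 h
Reagents that add atoms: N,N-dimethylformamide dimethyl acetal COC(OC)N(C)C
Why: Enaminone formation at the only acidic methyl group, then acid-catalysed 6-endo addition of the chelated phenol OH and loss of dimethylamine, closes ring C of the flavone half as a C2-unsubstituted chromone, and benzyl ethers are stable to both reagents.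

**Step 3**
Reactants: 6 5,7-bis(benzyloxy)-4H-chromen-4-one; 3 1-(benzyloxy)-2-(4-bromophenoxy)-4-chlorobenzene
Product: 8 5,7-bis(benzyloxy)-2-{4-[2-(benzyloxy)-5-chlorophenoxy]phenyl}-4H-chromen-4-one, via [5,7-bis(benzyloxy)-4-oxo-4H-chromen-2-yl]zinc chloride 7 (not isolated)
Conditions: 6 (1.3 equiv), TMPZnCl·LiCl (1.45 equiv), THF, 25 °C, 2 h; then 3 (1.0 equiv), Pd(PPh3)4 (5 mol %), THF, 55 °C, 12 h
Reagents that add atoms: none
Why: Deprotonative zincation and Negishi coupling, in which the hindered zinc amide without added Lewis acid removes the most acidic ring proton of the chromone (C2–H next to the ring oxygen), the resulting organozinc tolerates its own carbonyl group, and the triphenylphosphine–palladium catalyst inserts only into the C–Br bond, so the flavone C2–aryl bond forms while the electron-rich C–Cl bond is kept.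

**Step 4**
Reactants: 8 5,7-bis(benzyloxy)-2-{4-[2-(benzyloxy)-5-chlorophenoxy]phenyl}-4H-chromen-4-one
Product: 9 (4-(benzyloxy)-3-{4-[5,7-bis(benzyloxy)-4-oxo-4H-chromen-2-yl]phenoxy}phenyl)boronic acid
Conditions: B2(OH)4 (3 equiv), KOAc (3 equiv), PdCl(XPhos)(2'-aminobiphenyl-2-yl) (second-generation XPhos palladacycle, 2 mol %), XPhos (4 mol %), EtOH–THF 2:1, 80 °C, 6 h; aqueous work-up, trituration
Reagents that add atoms: tetrahydroxydiboron OB(O)B(O)O
Why: Miyaura-type borylation of an aryl chloride with tetrahydroxydiboron under a bulky dialkylbiarylphosphine–palladium catalyst gives the free boronic acid directly, with no pinacol ester to cleave, and potassium acetate is too weak a base to open the flavone or touch the benzyl ethers.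

**Step 5**
Reactants: 10 1-(2,6-dihydroxy-4-methoxyphenyl)ethan-1-one
Product: 11 1-[2-(benzyloxy)-6-hydroxy-4-methoxyphenyl]ethan-1-one
Conditions: BnBr (1.05 equiv), K2CO3 (1.2 equiv), acetone, reflux, 6 h
Reagents that add atoms: benzyl bromide BrCc1ccccc1
Why: Williamson ether synthesis that stops after one alkylation, because the two OH groups are equivalent and the remaining one becomes the hydrogen-bond donor to the acetyl carbonyl once its twin is benzylated.

**Step 6**
Reactants: 11 1-[2-(benzyloxy)-6-hydroxy-4-methoxyphenyl]ethan-1-one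
Product: 13 5-(benzyloxy)-7-methoxy-4H-chromen-4-one, via (E)-1-[2-(benzyloxy)-6-hydroxy-4-methoxyphenyl]-3-(dimethylamino)prop-2-en-1-one 12 (not isolated)
Conditions: Me2NCH(OMe)2 (3 equiv), toluene, 100 °C, 3 h; evaporate; conc. HCl (2 equiv), CH2Cl2, rt, 2 h
Reagents that add atoms: N,N-dimethylformamide dimethyl acetal COC(OC)N(C)C
Why: The same enaminone formation and acid-catalysed 6-endo addition–elimination as in step 2 closes ring C of the flavanone half before any aryl group is attached, with the 7-methoxy group already in place.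

**Step 7**
Reactants: 13 5-(benzyloxy)-7-methoxy-4H-chromen-4-one; 9 (4-(benzyloxy)-3-{4-[5,7-bis(benzyloxy)-4-oxo-4H-chromen-2-yl]phenoxy}phenyl)boronic acid
Product: 14 (2S)-5-(benzyloxy)-2-(4-(benzyloxy)-3-{4-[5,7-bis(benzyloxy)-4-oxo-4H-chromen-2-yl]phenoxy}phenyl)-7-methoxy-2,3-dihydro-4H-chromen-4-one
Conditions: [Rh(OH)(cod)]2 (3 mol %), (S)-MeO-F12-BIPHEP (6.6 mol %), 9 (1.5 equiv), H2O (2 equiv), CH2Cl2–toluene 1:1, 0 → 20 °C, 24 h
Reagents that add atoms: none
Why: Hayashi–Miyaura cycle, in which the boronic acid transmetalates to the hydroxo complex of monovalent rhodium, the aryl–rhodium species inserts the C2=C3 bond of chromone 13 with the aryl group going to C2, and protonation of the rhodium oxa-π-allyl enolate releases the flavanone and regenerates Rh–OH. The closest known reaction type is the rhodium–bisphosphine-catalysed asymmetric 1,4-addition of arylboronic acids to chromones to give flavanones. No ring is closed, since rings A and C are already present in 13; the step forms the C2–C1' bond that joins the two halves of the target. The new stereocentre C2 is set by the chiral bisphosphine on rhodium, which should shield the Si face so that the aryl group reaches the Re face of C2 and gives 2S. The step needs site selectivity, secured because only 13 has an unsubstituted C2, whereas the flavone enone in 9 and 14 is β,β-disubstituted and inert to aryl–rhodium insertion. It also needs protonation of the enolate to outrun ring opening to the 2'-hydroxychalcone, which the electron-poor ligand, the base-free weakly polar medium and the 5-O-benzyl group (no rhodium chelate, no acidic OH) should secure, so that 14 does not racemise.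

**Step 8**
Reactants: 14 (2S)-5-(benzyloxy)-2-(4-(benzyloxy)-3-{4-[5,7-bis(benzyloxy)-4-oxo-4H-chromen-2-yl]phenoxy}phenyl)-7-methoxy-2,3-dihydro-4H-chromen-4-one
Product: 15 (2S)-2-(3-{4-[5,7-dihydroxy-4-oxo-4H-chromen-2-yl]phenoxy}-4-hydroxyphenyl)-5-hydroxy-7-methoxy-2,3-dihydro-4H-chromen-4-one
Conditions: H2 (1 atm), 10% Pd/C, EtOAc–THF 1:1, rt; followed by LC–MS and stopped when the fourth benzyl group is gone
Reagents that add atoms: none
Why: Hydrogenolysis of the four aryl benzyl ethers under neutral conditions, which neither open nor epimerise the flavanone (C2 stays S), and O-debenzylation should be much faster than reduction of the conjugated flavone C2=C3 bond or cleavage of the cyclic benzylic C2–O bond.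

**Compound list**
1 | 4-bromophenol | Oc1ccc(Br)cc1 | starting material
2 | [2-(benzyloxy)-5-chlorophenyl]boronic acid | OB(O)c1cc(Cl)ccc1OCc1ccccc1 | starting material
3 | 1-(benzyloxy)-2-(4-bromophenoxy)-4-chlorobenzene | Clc1ccc(OCc2ccccc2)c(Oc2ccc(Br)cc2)c1 | intermediate
4 | 1-[2,4-bis(benzyloxy)-6-hydroxyphenyl]ethan-1-one | CC(=O)c1c(O)cc(OCc2ccccc2)cc1OCc1ccccc1 | starting material
5 | (E)-1-[2,4-bis(benzyloxy)-6-hydroxyphenyl]-3-(dimethylamino)prop-2-en-1-one | CN(C)/C=C/C(=O)c1c(O)cc(OCc2ccccc2)cc1OCc1ccccc1 | intermediate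
6 | 5,7-bis(benzyloxy)-4H-chromen-4-one | O=c1ccoc2cc(OCc3ccccc3)cc(OCc3ccccc3)c12 | intermediate
7 | [5,7-bis(benzyloxy)-4-oxo-4H-chromen-2-yl]zinc chloride | O=c1cc([Zn]Cl)oc2cc(OCc3ccccc3)cc(OCc3ccccc3)c12 | intermediate
8 | 5,7-bis(benzyloxy)-2-{4-[2-(benzyloxy)-5-chlorophenoxy]phenyl}-4H-chromen-4-one | O=c1cc(-c2ccc(Oc3cc(Cl)ccc3OCc3ccccc3)cc2)oc2cc(OCc3ccccc3)cc(OCc3ccccc3)c12 | intermediate
9 | (4-(benzyloxy)-3-{4-[5,7-bis(benzyloxy)-4-oxo-4H-chromen-2-yl]phenoxy}phenyl)boronic acid | OB(O)c1ccc(OCc2ccccc2)c(Oc2ccc(-c3cc(=O)c4c(OCc5ccccc5)cc(OCc5ccccc5)cc4o3)cc2)c1 | intermediate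
10 | 1-(2,6-dihydroxy-4-methoxyphenyl)ethan-1-one | CC(=O)c1c(O)cc(OC)cc1O | starting material
11 | 1-[2-(benzyloxy)-6-hydroxy-4-methoxyphenyl]ethan-1-one | CC(=O)c1c(O)cc(OC)cc1OCc1ccccc1 | intermediate
12 | (E)-1-[2-(benzyloxy)-6-hydroxy-4-methoxyphenyl]-3-(dimethylamino)prop-2-en-1-one | CN(C)/C=C/C(=O)c1c(O)cc(OC)cc1OCc1ccccc1 | intermediate
13 | 5-(benzyloxy)-7-methoxy-4H-chromen-4-one | COc1cc(OCc2ccccc2)c2c(c1)occc2=O | intermediate
14 | (2S)-5-(benzyloxy)-2-(4-(benzyloxy)-3-{4-[5,7-bis(benzyloxy)-4-oxo-4H-chromen-2-yl]phenoxy}phenyl)-7-methoxy-2,3-dihydro-4H-chromen-4-one | COc1cc(OCc2ccccc2)c2c(c1)O[C@H](c1ccc(OCc3ccccc3)c(Oc3ccc(-c4cc(=O)c5c(OCc6ccccc6)cc(OCc6ccccc6)cc5o4)cc3)c1)CC2=O | intermediate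
15 | (2S)-2-(3-{4-[5,7-dihydroxy-4-oxo-4H-chromen-2-yl]phenoxy}-4-hydroxyphenyl)-5-hydroxy-7-methoxy-2,3-dihydro-4H-chromen-4-one | COc1cc(O)c2c(c1)O[C@H](c1ccc(O)c(Oc3ccc(-c4cc(=O)c5c(O)cc(O)cc5o4)cc3)c1)CC2=O | target

**Step count and risks**
Total step count: 8. Longest linear sequence: 5 (steps 2, 3, 4, 7, 8).

Steps most likely to fail:

1. Step 7. Insertion into the electron-rich 5,7-dioxygenated chromone may be slow, so that protodeboronation of 9 competes, or the enantiomeric purity may erode through ring opening of the rhodium enolate. The fallback sets out from 13 and 9. A racemic conjugate addition with the more electrophilic achiral catalyst of divalent palladium, Pd(OCOCF3)2/2,2'-bipyridine in aqueous acetic acid–THF, would give racemic 5-(benzyloxy)-2-(4-(benzyloxy)-3-{4-[5,7-bis(benzyloxy)-4-oxo-4H-chromen-2-yl]phenoxy}phenyl)-7-methoxy-2,3-dihydro-4H-chromen-4-one F1. Kinetic resolution by asymmetric transfer hydrogenation would follow, with RuCl(p-cymene)[(R,R)-TsDPEN] or its enantiomer (whichever reduces the 2R ketone faster) and HCO2H/Et3N. This would reduce the (2R)-flavanone to the cis alcohol (2R,4R)-5-(benzyloxy)-2-(4-(benzyloxy)-3-{4-[5,7-bis(benzyloxy)-4-oxo-4H-chromen-2-yl]phenoxy}phenyl)-7-methoxy-3,4-dihydro-2H-chromen-4-ol F2 and leave the (2S)-ketone, separated by chromatography. The fallback comes back to the route at 14.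

2. Step 3. Zincation may occur at C3, directed by the C4 carbonyl and the 5-benzyloxy group, instead of at C2, or the electron-poor organozinc may transmetalate slowly. The fallback sets out from 3 and 6. Magnesium insertion into the C–Br bond of 3 (Mg, LiCl, THF) would give {4-[2-(benzyloxy)-5-chlorophenoxy]phenyl}magnesium bromide F3. Copper-catalysed 1,4-addition to 6 (CuBr·SMe2 10 mol %, Me3SiCl, THF, −40 → 0 °C) would give {[5,7-bis(benzyloxy)-2-{4-[2-(benzyloxy)-5-chlorophenoxy]phenyl}-2H-chromen-4-yl]oxy}trimethylsilane F4. Acidic work-up would give racemic 5,7-bis(benzyloxy)-2-{4-[2-(benzyloxy)-5-chlorophenoxy]phenyl}-2,3-dihydro-4H-chromen-4-one F5. Dehydrogenation with catalytic I2 in DMSO at 120 °C would then give the flavone, and the fallback comes back to the route at 8.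

3. Step 1. Protodeboronation and oxidative hydroxylation of the ortho-alkoxy boronic acid may outrun the slow transmetalation to copper. The fallback sets out from 1. SNAr with 4-chloro-2-fluorobenzaldehyde F6 (purchased; K2CO3, DMF, 90 °C; fluoride activated by the ortho formyl group) would give 2-(4-bromophenoxy)-4-chlorobenzaldehyde F7. Baeyer–Villiger oxidation (mCPBA, CH2Cl2) would give 2-(4-bromophenoxy)-4-chlorophenyl formate F8, and methanolysis (K2CO3, MeOH) would give 2-(4-bromophenoxy)-4-chlorophenol F9. Benzylation (BnBr, K2CO3, acetone) comes back to the route at 3.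

**Further compounds**
F1 | step 7 | racemic 5-(benzyloxy)-2-(4-(benzyloxy)-3-{4-[5,7-bis(benzyloxy)-4-oxo-4H-chromen-2-yl]phenoxy}phenyl)-7-methoxy-2,3-dihydro-4H-chromen-4-one | COc1cc(OCc2ccccc2)c2c(c1)OC(c1ccc(OCc3ccccc3)c(Oc3ccc(-c4cc(=O)c5c(OCc6ccccc6)cc(OCc6ccccc6)cc5o4)cc3)c1)CC2=O
F2 | step 7 | (2R,4R)-5-(benzyloxy)-2-(4-(benzyloxy)-3-{4-[5,7-bis(benzyloxy)-4-oxo-4H-chromen-2-yl]phenoxy}phenyl)-7-methoxy-3,4-dihydro-2H-chromen-4-ol | COc1cc(OCc2ccccc2)c2c(c1)O[C@@H](c1ccc(OCc3ccccc3)c(Oc3ccc(-c4cc(=O)c5c(OCc6ccccc6)cc(OCc6ccccc6)cc5o4)cc3)c1)C[C@H]2O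
F3 | step 3 | {4-[2-(benzyloxy)-5-chlorophenoxy]phenyl}magnesium bromide | Br[Mg]c1ccc(Oc2cc(Cl)ccc2OCc2ccccc2)cc1
F4 | step 3 | {[5,7-bis(benzyloxy)-2-{4-[2-(benzyloxy)-5-chlorophenoxy]phenyl}-2H-chromen-4-yl]oxy}trimethylsilane | C[Si](C)(C)OC1=CC(c2ccc(Oc3cc(Cl)ccc3OCc3ccccc3)cc2)Oc2cc(OCc3ccccc3)cc(OCc3ccccc3)c12
F5 | step 3 | racemic 5,7-bis(benzyloxy)-2-{4-[2-(benzyloxy)-5-chlorophenoxy]phenyl}-2,3-dihydro-4H-chromen-4-one | O=C1CC(c2ccc(Oc3cc(Cl)ccc3OCc3ccccc3)cc2)Oc2cc(OCc3ccccc3)cc(OCc3ccccc3)c12
F6 | step 1 | 4-chloro-2-fluorobenzaldehyde | O=Cc1ccc(Cl)cc1F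
F7 | step 1 | 2-(4-bromophenoxy)-4-chlorobenzaldehyde | O=Cc1ccc(Cl)cc1Oc1ccc(Br)cc1
F8 | step 1 | 2-(4-bromophenoxy)-4-chlorophenyl formate | O=COc1ccc(Cl)cc1Oc1ccc(Br)cc1
F9 | step 1 | 2-(4-bromophenoxy)-4-chlorophenol | Oc1ccc(Cl)cc1Oc1ccc(Br)cc1
A1 | direct plan | 5,7-bis(benzyloxy)-2-(4-fluorophenyl)-4H-chromen-4-one | O=c1cc(-c2ccc(F)cc2)oc2cc(OCc3ccccc3)cc(OCc3ccccc3)c12
A2 | direct plan | 4-(benzyloxy)-3-hydroxybenzaldehyde | O=Cc1ccc(OCc2ccccc2)c(O)c1
A3 | direct plan | 4-(benzyloxy)-3-{4-[5,7-bis(benzyloxy)-4-oxo-4H-chromen-2-yl]phenoxy}benzaldehyde | O=Cc1ccc(OCc2ccccc2)c(Oc2ccc(-c3cc(=O)c4c(OCc5ccccc5)cc(OCc5ccccc5)cc4o3)cc2)c1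
A4 | direct plan | 1-(2,6-dihydroxy-4-methoxyphenyl)ethan-1-one | CC(=O)c1c(O)cc(OC)cc1O
A5 | direct plan | (E)-3-(4-(benzyloxy)-3-{4-[5,7-bis(benzyloxy)-4-oxo-4H-chromen-2-yl]phenoxy}phenyl)-1-(2,6-dihydroxy-4-methoxyphenyl)prop-2-en-1-one | COc1cc(O)c(C(=O)/C=C/c2ccc(OCc3ccccc3)c(Oc3ccc(-c4cc(=O)c5c(OCc6ccccc6)cc(OCc6ccccc6)cc5o4)cc3)c2)c(O)c1
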